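**Retrosynthetic overview**
- Target ⇐ B-alkyl Suzuki coupling of 3-bromofuran-2(5H)-one with a C9-vinyl decalin triol (C12–C13 bond).
- Triol ⇐ hydride reduction, after a formaldehyde aldol at C4 (gives the gem-bis(hydroxymethyl) carbon) and C8 ester epimerisation of a bicyclic aldehyde ester.
- Both carbocycles ⇐ one enantioselective enamine/photoredox radical bicyclisation of an acyclic aldehyde–alkene–dienoate: ring A closes first (C4–C5), then ring B (C10–C9).
- Acyclic chain ⇐ Z-selective Still–Gennari olefination with acrolein of an α-alkylated phosphonoacetate; the E-trisubstituted alkene ⇐ 1,2-metalate rearrangement of lithiated 2,3-dihydrofuran.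

Labdane numbering (C1–C20) is used for positions.

Assumption: the (2R,5R) imidazolidinone gives the ent configuration at C5 (mirror of the sense reported for the (2S,5S) catalyst in polyene cyclisations); if the sense is the reverse, the (2S,5S) catalyst is used and nothing else changes.

**Route**

Step 1
Reactants: 1 2,3-dihydrofuran; 2 2-(4-chlorobutyl)-1,3-dioxolane
Product: 7 (3E)-8-(1,3-dioxolan-2-yl)-4-methyloct-3-en-1-ol, via 5-lithio-2,3-dihydrofuran 3 (not isolated), via [4-(1,3-dioxolan-2-yl)butyl]lithium 4 (not isolated), via mixed lithium cuprate 5 (not isolated), via alkenylcopper alkoxide 6 (not isolated)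
Conditions: 1, t-BuLi, THF, −78 to 0 °C; 2, Li, DTBB (cat.), THF, −78 °C, then CuBr·SMe2, Et2O/Me2S, −78 °C; combine, −78 °C to rt; MeI, 0 °C to rt; aq NH4Cl/NH3
Reagents that add atoms: iodomethane, CI; in the intermediates only: tert-butyllithium, [Li]C(C)(C)C; lithium, [Li]; copper(I) bromide, [Cu]Br
Why: Kocienski 1,2-metalate rearrangement, in which the alkyl group migrates from copper to the α-alkoxyalkenyl carbon with inversion while the ring opens and the alkenylcopper is then methylated with retention, so the two chain ends are trans across the new trisubstituted alkene (E).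

Step 2
Reactants: 7 (3E)-8-(1,3-dioxolan-2-yl)-4-methyloct-3-en-1-ol
Product: 8 2-[(5E)-8-iodo-5-methyloct-5-en-1-yl]-1,3-dioxolane
Conditions: I2, PPh3, imidazole, CH2Cl2, 0 °C to rt
Reagents that add atoms: iodine, II
Why: Appel-type iodination of the primary alcohol through an alkoxyphosphonium ion, buffered by imidazole so that the acetal and the alkene geometry are untouched.

Step 3
Reactants: 8 2-[(5E)-8-iodo-5-methyloct-5-en-1-yl]-1,3-dioxolane; 9 methyl 2-[bis(2,2,2-trifluoroethoxy)phosphoryl]acetate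
Product: 10 methyl (5E)-2-[bis(2,2,2-trifluoroethoxy)phosphoryl]-10-(1,3-dioxolan-2-yl)-6-methyldec-5-enoate (racemic at C2)
Conditions: 9 (1.5 equiv), NaH, DMF, 0 °C; then 8, 50 °C
Reagents that add atoms: none
Why: SN2 C-alkylation of the stabilised phosphonoacetate anion by the unhindered primary iodide, with excess phosphonate to suppress dialkylation.

Step 4
Reactants: 10 methyl (5E)-2-[bis(2,2,2-trifluoroethoxy)phosphoryl]-10-(1,3-dioxolan-2-yl)-6-methyldec-5-enoate; 11 acrolein
Product: 12 methyl (2Z)-2-[(3E)-8-(1,3-dioxolan-2-yl)-4-methyloct-3-en-1-yl]penta-2,4-dienoate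
Conditions: KHMDS, 18-crown-6, THF, −78 °C; then 11, −78 °C
Reagents that add atoms: none
Why: Still–Gennari Horner–Wadsworth–Emmons olefination, whose fast irreversible elimination from the kinetic adduct places the vinyl group cis to CO2Me (2Z), the geometry that later puts the C9 substituent equatorial.

Step 5
Reactants: 12 methyl (2Z)-2-[(3E)-8-(1,3-dioxolan-2-yl)-4-methyloct-3-en-1-yl]penta-2,4-dienoate
Product: 13 methyl (2Z)-2-[(3E)-4-methyl-9-oxonon-3-en-1-yl]penta-2,4-dienoate
Conditions: 1 M HCl, THF/H2O, rt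
Reagents that add atoms: water, O
Why: Acid-catalysed acetal hydrolysis under conditions too mild to hydrate the trisubstituted alkene or isomerise the dienoate.

Step 6
Reactants: 13 methyl (2Z)-2-[(3E)-4-methyl-9-oxonon-3-en-1-yl]penta-2,4-dienoate
Product: 14 methyl (1R,2R,4aR,5S,8aR)-1-ethenyl-5-formyl-8a-methyldecahydronaphthalene-2-carboxylate (trans-decalin; C8 ester mixture, drawn as the expected major axial epimer)
Conditions: (2R,5R)-2-tert-butyl-3-methyl-5-(naphthalen-1-ylmethyl)imidazolidin-4-one·TFA (30 mol%), Ir(Fmppy)2(dtbbpy)PF6 (2 mol%), H2O (2 equiv), DME (0.02 M), blue LEDs, −20 °C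
Reagents that add atoms: none
Why: Proposed new method: a redox-neutral enamine/photoredox radical bicyclisation in which excited Ir(III) oxidises the chiral enamine to a radical cation whose open face attacks C5 of the E-alkene 6-endo (sets C5, enantiodetermining), the nucleophilic tertiary C10 radical closes 6-endo on the β-carbon of the Z-dienoate through a chair–chair array (sets the trans ring fusion at C10 and the equatorial vinyl at C9), and the electrophilic α-ester radical at C8 is reduced by Ir(II) to the enolate and protonated (C8 is corrected in step 7); the closest known reactions are the imidazolidinone organo-SOMO polyene cyclisations with alternating acrylonitrile acceptors and the photoredox/enamine intramolecular α-alkylation of aldehydes with olefins.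

Step 7
Reactants: 14 methyl (1R,2R,4aR,5S,8aR)-1-ethenyl-5-formyl-8a-methyldecahydronaphthalene-2-carboxylate
Product: 16 methyl (1R,2S,4aS,5R,8aS)-1-ethenyl-5-formyl-5-(hydroxymethyl)-8a-methyldecahydronaphthalene-2-carboxylate, via C8-epimerised aldehyde ester 15 (not isolated)
Conditions: NaOMe (0.5 equiv), MeOH, 50 °C; then (CH2O)n (3 equiv), 0 °C to rt
Reagents that add atoms: formaldehyde (from paraformaldehyde), C=O
Why: Methoxide equilibrates the C8 ester through its enolate to the equatorial epimer (the axial ester is 1,3-diaxial to the C10 methyl) and the C4 aldehyde enolate then undergoes a crossed aldol with formaldehyde to make C4 quaternary, its configuration being irrelevant because both substituents end as CH2OH.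

Step 8
Reactants: 16 methyl (1R,2S,4aS,5R,8aS)-1-ethenyl-5-formyl-5-(hydroxymethyl)-8a-methyldecahydronaphthalene-2-carboxylate
Product: 17 [(1R,2S,4aS,8aS)-1-ethenyl-8a-methyloctahydronaphthalene-2,5,5(1H)-triyl]trimethanol
Conditions: LiAlH4 (4 equiv), THF, 0 °C to rt; Fieser work-up
Reagents that add atoms: none
Why: Hydride reduction of the aldehyde and the ester to primary alcohols under non-enolising conditions, which keeps the C8 configuration, leaves the vinyl group alone and converges any over-reduced diol from step 7 onto the same triol.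

Step 9
Reactants: 17 [(1R,2S,4aS,8aS)-1-ethenyl-8a-methyloctahydronaphthalene-2,5,5(1H)-triyl]trimethanol; 18 3-bromofuran-2(5H)-one
Product: 20 3-{2-[(1R,2S,4aS,8aS)-2,5,5-tris(hydroxymethyl)-8a-methyldecahydronaphthalen-1-yl]ethyl}furan-2(5H)-one (target), via B-alkyl-9-BBN adduct 19 (not isolated)
Conditions: 9-BBN (5 equiv), THF, 0 °C to rt; then 18, Pd(dppf)Cl2 (5 mol%), AsPh3 (5 mol%), 3 M aq K3PO4, DMF, rt
Reagents that add atoms: 9-borabicyclo[3.3.1]nonane, B1C2CCCC1CCC2 (its boron stays only in 19)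
Why: Anti-Markovnikov hydroboration of the terminal vinyl group followed by B-alkyl Suzuki–Miyaura coupling with the α-bromobutenolide forms C12–C13 without touching a stereocentre, the excess 9-BBN covering the three hydroxyls whose borinates hydrolyse in the aqueous base.

**Compound list**

1 | 2,3-dihydrofuran | C1=COCC1 | starting material
2 | 2-(4-chlorobutyl)-1,3-dioxolane | ClCCCCC1OCCO1 | starting material
3 | 5-lithio-2,3-dihydrofuran | [Li]C1=CCCO1 | intermediate (not isolated)
4 | [4-(1,3-dioxolan-2-yl)butyl]lithium | [Li]CCCCC1OCCO1 | intermediate (not isolated)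
5 | lithium [4-(1,3-dioxolan-2-yl)butyl](4,5-dihydrofuran-2-yl)cuprate | O1CCC=C1[Cu-]CCCCC1OCCO1.[Li+] | intermediate (not isolated)
6 | lithium (3Z)-4-cuprio-8-(1,3-dioxolan-2-yl)oct-3-en-1-olate (Cu cis to the CH2CH2O chain) | [Li+].[O-]CC/C=C(\[Cu])CCCCC1OCCO1 | intermediate (not isolated)
7 | (3E)-8-(1,3-dioxolan-2-yl)-4-methyloct-3-en-1-ol | OCC/C=C(\C)CCCCC1OCCO1 | intermediate
8 | 2-[(5E)-8-iodo-5-methyloct-5-en-1-yl]-1,3-dioxolane | ICC/C=C(\C)CCCCC1OCCO1 | intermediate
9 | methyl 2-[bis(2,2,2-trifluoroethoxy)phosphoryl]acetate | COC(=O)CP(=O)(OCC(F)(F)F)OCC(F)(F)F | starting material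
10 | methyl (5E)-2-[bis(2,2,2-trifluoroethoxy)phosphoryl]-10-(1,3-dioxolan-2-yl)-6-methyldec-5-enoate (racemic at C2) | COC(=O)C(CC/C=C(\C)CCCCC1OCCO1)P(=O)(OCC(F)(F)F)OCC(F)(F)F | intermediate
11 | acrolein (prop-2-enal) | C=CC=O | starting material
12 | methyl (2Z)-2-[(3E)-8-(1,3-dioxolan-2-yl)-4-methyloct-3-en-1-yl]penta-2,4-dienoate | C=C/C=C(C(=O)OC)/CC/C=C(\C)CCCCC1OCCO1 | intermediate
13 | methyl (2Z)-2-[(3E)-4-methyl-9-oxonon-3-en-1-yl]penta-2,4-dienoate | C=C/C=C(C(=O)OC)/CC/C=C(\C)CCCCC=O | intermediate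
14 | methyl (1R,2R,4aR,5S,8aR)-1-ethenyl-5-formyl-8a-methyldecahydronaphthalene-2-carboxylate (axial C8 ester, equatorial C4 CHO) | C[C@@]12CCC[C@H](C=O)[C@H]1CC[C@@H](C(=O)OC)[C@H]2C=C | intermediate
15 | methyl (1R,2S,4aR,5S,8aR)-1-ethenyl-5-formyl-8a-methyldecahydronaphthalene-2-carboxylate (equatorial C8 ester) | C[C@@]12CCC[C@H](C=O)[C@H]1CC[C@H](C(=O)OC)[C@H]2C=C | intermediate (not isolated)
16 | methyl (1R,2S,4aS,5R,8aS)-1-ethenyl-5-formyl-5-(hydroxymethyl)-8a-methyldecahydronaphthalene-2-carboxylate | C[C@@]12CCC[C@](C=O)(CO)[C@H]1CC[C@H](C(=O)OC)[C@H]2C=C | intermediate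
17 | [(1R,2S,4aS,8aS)-1-ethenyl-8a-methyloctahydronaphthalene-2,5,5(1H)-triyl]trimethanol | C[C@@]12CCCC(CO)(CO)[C@H]1CC[C@H](CO)[C@H]2C=C | intermediate
18 | 3-bromofuran-2(5H)-one | O=C1OCC=C1Br | starting material
19 | 9-{2-[(1R,2S,4aS,8aS)-2,5,5-tris(hydroxymethyl)-8a-methyldecahydronaphthalen-1-yl]ethyl}-9-borabicyclo[3.3.1]nonane | C[C@@]12CCCC(CO)(CO)[C@H]1CC[C@H](CO)[C@H]2CCB1C2CCCC1CCC2 | intermediate (not isolated)
20 | 3-{2-[(1R,2S,4aS,8aS)-2,5,5-tris(hydroxymethyl)-8a-methyldecahydronaphthalen-1-yl]ethyl}furan-2(5H)-one | C[C@@]12CCCC(CO)(CO)[C@H]1CC[C@H](CO)[C@H]2CCC1=CCOC1=O | target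

**Step count**
Total: 9 steps. Longest linear sequence: 9 steps (1/2 → 20); compounds 9, 11 and 18 are bought.

**Three steps most likely to fail, with fallbacks**

Step 6 (the bicyclisation). The termination by reduction of the α-ester radical is unprecedented in this setting, and the conjugated Z-dienoate can be isomerised by triplet sensitisation or attacked by radicals, which would erode C9. The fallback carries the vinyl group masked as a selenide, so that the acceptor is a simple enoate. It sets out from 10 (with 11) and comes back at 14. Benzeneselenol is added to acrolein 11 to give 3-(phenylselanyl)propanal F1. Still–Gennari olefination of 10 with it gives methyl (2Z)-2-[(3E)-8-(1,3-dioxolan-2-yl)-4-methyloct-3-en-1-yl]-5-(phenylselanyl)pent-2-enoate F2. Acid hydrolysis of the acetal gives methyl (2Z)-2-[(3E)-4-methyl-9-oxonon-3-en-1-yl]-5-(phenylselanyl)pent-2-enoate F3. The same enamine/photoredox bicyclisation gives the 1-[2-(phenylselanyl)ethyl] analogue of 14, F4. Oxidation with NaIO4 and selenoxide syn-elimination on warming unveils the vinyl group and gives 14.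

Step 9 (hydroboration and Suzuki coupling on the free triol with a base-sensitive bromobutenolide). The fallback builds the butenolide by enolate alkylation instead. It sets out from 17 and comes back at 20. Silylation (TBSCl, imidazole) gives the tris(tert-butyldimethylsilyl) ether of 17, F5. Hydroboration–iodination (9-BBN; then I2, NaOMe) gives the primary iodide F6. Alkylation of the LDA-generated enolate of 3-(phenylsulfanyl)oxolan-2-one with F6 (THF/HMPA) gives the α-alkyl-α-phenylsulfanyl lactone F7. Oxidation with mCPBA and thermal sulfoxide elimination gives the tris-silylated butenolide F8, and HF·pyridine removes the silyl groups to give 20.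

Step 1 (four-component metalate rearrangement with a functionalised organolithium). The fallback reverses the roles, bringing the chain in as the electrophile and methyl as the nucleophile. It sets out from 1 and 2 and comes back at 7. Finkelstein exchange (NaI, acetone) converts 2 into 2-(4-iodobutyl)-1,3-dioxolane F9. Alkylation of 5-lithio-2,3-dihydrofuran 3 with F9 gives 5-[4-(1,3-dioxolan-2-yl)butyl]-2,3-dihydrofuran F10. Nickel-catalysed coupling with MeMgBr (NiCl2(PPh3)2, toluene, reflux) opens the enol ether with retention, so methyl ends cis and the long chain trans to the CH2CH2OH arm, and gives 7.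

**Further compounds**

F1 | step 6 | 3-(phenylselanyl)propanal | O=CCC[Se]c1ccccc1
F2 | step 6 | methyl (2Z)-2-[(3E)-8-(1,3-dioxolan-2-yl)-4-methyloct-3-en-1-yl]-5-(phenylselanyl)pent-2-enoate | c1ccccc1[Se]CC/C=C(C(=O)OC)/CC/C=C(\C)CCCCC1OCCO1
F3 | step 6 | methyl (2Z)-2-[(3E)-4-methyl-9-oxonon-3-en-1-yl]-5-(phenylselanyl)pent-2-enoate | c1ccccc1[Se]CC/C=C(C(=O)OC)/CC/C=C(\C)CCCCC=O
F4 | step 6 | methyl (1R,2R,4aR,5S,8aR)-5-formyl-8a-methyl-1-[2-(phenylselanyl)ethyl]decahydronaphthalene-2-carboxylate (C8 mixture, drawn axial) | C[C@@]12CCC[C@H](C=O)[C@H]1CC[C@@H](C(=O)OC)[C@H]2CC[Se]c1ccccc1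
F5 | step 9 | tris(tert-butyldimethylsilyl) ether of 17 | C[C@@]12CCCC(CO[Si](C)(C)C(C)(C)C)(CO[Si](C)(C)C(C)(C)C)[C@H]1CC[C@H](CO[Si](C)(C)C(C)(C)C)[C@H]2C=C
F6 | step 9 | tris(tert-butyldimethylsilyl) ether of the 1-(2-iodoethyl) analogue of 17 | C[C@@]12CCCC(CO[Si](C)(C)C(C)(C)C)(CO[Si](C)(C)C(C)(C)C)[C@H]1CC[C@H](CO[Si](C)(C)C(C)(C)C)[C@H]2CCI
F7 | step 9 | 3-(phenylsulfanyl)-3-{2-[tris-silylated decalinyl]ethyl}oxolan-2-one (mixture at the lactone α-carbon) | C[C@@]12CCCC(CO[Si](C)(C)C(C)(C)C)(CO[Si](C)(C)C(C)(C)C)[C@H]1CC[C@H](CO[Si](C)(C)C(C)(C)C)[C@H]2CCC1(Sc3ccccc3)CCOC1=O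
F8 | step 9 | tris(tert-butyldimethylsilyl) ether of 20 | C[C@@]12CCCC(CO[Si](C)(C)C(C)(C)C)(CO[Si](C)(C)C(C)(C)C)[C@H]1CC[C@H](CO[Si](C)(C)C(C)(C)C)[C@H]2CCC1=CCOC1=O
F9 | step 1 | 2-(4-iodobutyl)-1,3-dioxolane | ICCCCC1OCCO1
F10 | step 1 | 5-[4-(1,3-dioxolan-2-yl)butyl]-2,3-dihydrofuran | C1CC=C(O1)CCCCC1OCCO1
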